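**Strategy.** The cyclohexenone core (C1 ketone, C2 OAc, C3 Me, C4 OH, C5 CH2, C6 alkylidene) is cut into two three-carbon pieces across C5–C6 and C2=C3. Dibenzyl acetonedicarboxylate supplies C6–C1–C2, whose two carbons α to the C1 ketone act as a double nucleophile; (R)-acetyloxirane supplies C5–C4–C3 with the C4 stereocentre. In one operation the enolate opens the oxirane, the O-4 alkoxide lactonises onto the C6 carboxyl (a temporary γ-lactone that exploits the 1,3-relation of O-4 and C6 and guards C4), and the second methylene condenses with the acetyl group. Epoxidation and two decarboxylations unveil the diosphenol; aldol condensation with an angelate-bearing ketone and enol acetylation finish.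

Key step: step 3

Remark: the target is read from the SMILES as the (E)-alkylidene, the (S)-angelate carbinol and the (R)-ring carbinol. The ring locants C1–C6 defined above are used in the Why lines for the corresponding carbons of all intermediates; systematic names carry their own locants.

Step 1
Reactants: 1 methyl (2R)-oxirane-2-carboxylate
Product: 2 (2R)-N-methoxy-N-methyloxirane-2-carboxamide
Conditions: MeNHOMe·HCl, LiN(SiMe3)2, THF, −78 → −20 °C
Reagents that add atoms: N,O-dimethylhydroxylamine hydrochloride (CNOC.Cl)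
Why: Weinreb amide formation by aminolysis of the ester with the lithium amide of the hydroxylamine should be faster at low temperature than oxirane opening, and the stereocentre is not involved.

Step 2
Reactants: 2 (2R)-N-methoxy-N-methyloxirane-2-carboxamide
Product: 3 1-[(2R)-oxiran-2-yl]ethan-1-one
Conditions: MeLi, Et2O, −78 °C; aq NH4Cl
Reagents that add atoms: methyllithium ([Li]C)
Why: Weinreb ketone synthesis, in which the chelated tetrahedral intermediate stops at mono-addition and MeLi should not open the oxirane at −78 °C, so the (R) centre is carried through unchanged.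

Step 3
Reactants: 4 dibenzyl 3-oxopentanedioate; 3 1-[(2R)-oxiran-2-yl]ethan-1-one
Product: 8 benzyl (1S,5R)-4-methyl-2,7-dioxo-6-oxabicyclo[3.2.1]oct-3-ene-3-carboxylate, via hydroxy ketone 5 (not isolated), via keto lactone 6 (not isolated), via bicyclic aldol 7 (not isolated)
Conditions: NaH (1.0 equiv), THF, 0 → 50 °C; AcOH
Reagents that add atoms: none
Why: The sodium enolate of 4 should open the oxirane of 3 at its unhindered CH2 terminus (SN2, the adjacent carbinol carbon untouched) to forge C5–C6, the O-4 alkoxide then attacks the neighbouring benzyl ester (5-exo-trig) to give γ-lactone 6, and the remaining active methylene adds to the acetyl carbonyl (6-(enolexo)-exo-trig aldol) and dehydrates by E1cB to the C2=C3 alkene inside a 6-oxabicyclo[3.2.1]octene. The closest known reactions are the acetoacetic ester–epoxide synthesis of α-acyl-γ-butyrolactones and the Knoevenagel-type [3+3] annulations of acetonedicarboxylates. The C4 stereocentre comes unchanged from 3; the bridgehead C6 is epimerisable in 6 and is drawn into the cis-fused lactone by the ring closure, and no other stereocentre survives the dehydration. The aldol must start from C2 and not from the acetyl methyl group (Robinson mode), which the roughly eight pKa units between a β-keto ester CH2 and a methyl ketone should secure; the same gap should make ring closure faster than enolisation at C4. C- over O-alkylation and attack at the terminal oxirane carbon follow the behaviour of soft 1,3-dicarbonyl enolates towards epoxides, and the symmetry of 4 removes any question of which methylene reacts first. The lactone then keeps O-4 acylated and C6 non-enolisable (bridgehead) through the next three steps.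

Step 4
Reactants: 8 benzyl (1S,5R)-4-methyl-2,7-dioxo-6-oxabicyclo[3.2.1]oct-3-ene-3-carboxylate
Product: 9 benzyl (1S,5R)-3,4-epoxy-4-methyl-2,7-dioxo-6-oxabicyclo[3.2.1]octane-3-carboxylate
Conditions: t-BuOOH (anhydrous), DBU (cat.), CH2Cl2, −20 → 0 °C
Reagents that add atoms: tert-butyl hydroperoxide (CC(C)(C)OO)
Why: Weitz–Scheffer nucleophilic epoxidation of the doubly activated alkylidene β-keto ester puts the oxygen on C2; the face of attack is irrelevant because both oxirane carbons become sp2 again in step 5.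

Step 5
Reactants: 9 benzyl (1S,5R)-3,4-epoxy-4-methyl-2,7-dioxo-6-oxabicyclo[3.2.1]octane-3-carboxylate
Product: 11 (1S,5R)-3-hydroxy-4-methyl-6-oxabicyclo[3.2.1]oct-3-ene-2,7-dione, via glycidic acid 10 (not isolated)
Conditions: H2 (1 atm), Pd/C, EtOAc, 25 °C; then 45 °C
Reagents that add atoms: none
Why: Hydrogenolysis of the benzyl ester gives a glycidic acid that should lose CO2 with opening of the oxirane (Darzens glycidic acid decarboxylation), leaving the oxygen on C2 and regenerating C2=C3 as the hydrogen-bonded diosphenol.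

Step 6
Reactants: 11 (1S,5R)-3-hydroxy-4-methyl-6-oxabicyclo[3.2.1]oct-3-ene-2,7-dione
Product: 12 (4R)-2,4-dihydroxy-3-methylcyclohex-2-en-1-one
Conditions: LiOH, THF–H2O, 0 °C; then AcOH to pH 5, 40 °C
Reagents that add atoms: none
Why: Hydroxide should open the non-enolisable β-keto lactone at the lactone carbonyl (the ring ketone is deactivated as the diosphenolate), and the freed β-keto acid decarboxylates on gentle acidification; C4 keeps its configuration because the acyl–oxygen bond is the one cleaved.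

Step 7
Reactants: 12 (4R)-2,4-dihydroxy-3-methylcyclohex-2-en-1-one
Product: 13 (4R)-2,4-bis[(tert-butyldimethylsilyl)oxy]-3-methylcyclohex-2-en-1-one
Conditions: TBSCl, imidazole, DMF, 0 → 25 °C
Reagents that add atoms: tert-butyldimethylsilyl chloride (CC(C)(C)[Si](C)(C)Cl)
Why: Imidazole-promoted silylation masks both the acidic enol OH and the secondary alcohol so that step 10 can generate a single enolate.

Step 8
Reactants: 14 6-methylhept-5-en-2-one
Product: 16 (3S)-3-hydroxy-6-methylhept-5-en-2-one, via aminoxy ketone 15 (not isolated)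
Conditions: D-proline (20 mol %), PhNO (slow addition), DMSO, 25 °C, ketone in excess; then CuSO4·5H2O (30 mol %), MeOH, 0 °C
Reagents that add atoms: nitrosobenzene (O=Nc1ccccc1)
Why: Proline-catalysed α-aminoxylation (O-nitroso aldol) through the more substituted enamine of the methyl ketone, with D-proline expected to deliver the (3S) centre, followed by copper-catalysed N–O cleavage that leaves the trisubstituted alkene untouched.

Step 9
Reactants: 16 (3S)-3-hydroxy-6-methylhept-5-en-2-one; 17 (2Z)-2-methylbut-2-enoic acid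
Product: 19 (3S)-6-methyl-2-oxohept-5-en-3-yl (2Z)-2-methylbut-2-enoate, via mixed anhydride 18 (not isolated)
Conditions: 17, 2,4,6-trichlorobenzoyl chloride, Et3N, toluene, 25 °C; filter; then 16, 70 °C
Reagents that add atoms: none
Why: Yamaguchi-type esterification with the preformed mixed anhydride in the absence of a nucleophilic amine should avoid Z-to-E isomerisation of the angelate and epimerisation of the α-acyloxy ketone.

Step 10
Reactants: 13 (4R)-2,4-bis[(tert-butyldimethylsilyl)oxy]-3-methylcyclohex-2-en-1-one; 19 (3S)-6-methyl-2-oxohept-5-en-3-yl (2Z)-2-methylbut-2-enoate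
Product: 20 (3S)-2-{(5R)-3,5-bis[(tert-butyldimethylsilyl)oxy]-4-methyl-2-oxocyclohex-3-en-1-yl}-2-hydroxy-6-methylhept-5-en-3-yl (2Z)-2-methylbut-2-enoate
Conditions: LiN(iPr)2, THF, −78 °C; CeCl3; 19, −78 °C; aq NH4Cl at −78 °C
Reagents that add atoms: none
Why: Kinetic α'-deprotonation of the enone at C6 and cerium-mediated aldol addition to the methyl ketone (the cerium enolate is less basic, which should suppress proton transfer); the two new stereocentres are not controlled and are removed in step 11.

Step 11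
Reactants: 20 (3S)-2-{(5R)-3,5-bis[(tert-butyldimethylsilyl)oxy]-4-methyl-2-oxocyclohex-3-en-1-yl}-2-hydroxy-6-methylhept-5-en-3-yl (2Z)-2-methylbut-2-enoate
Product: 22 (2E,3S)-2-{(5R)-3,5-bis[(tert-butyldimethylsilyl)oxy]-4-methyl-2-oxocyclohex-3-en-1-ylidene}-6-methylhept-5-en-3-yl (2Z)-2-methylbut-2-enoate, via mesylate 21 (not isolated)
Conditions: MsCl, Et3N, CH2Cl2, 0 → 25 °C
Reagents that add atoms: none
Why: Sulfene-mediated mesylation of the tertiary alcohol and E1cB elimination through the C6 enolate (aldol condensation) should favour the E-alkylidene, in which the bulky acyloxy-bearing carbon lies syn to C5H2 and the methyl group syn to the carbonyl.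

Step 12
Reactants: 22 (2E,3S)-2-{(5R)-3,5-bis[(tert-butyldimethylsilyl)oxy]-4-methyl-2-oxocyclohex-3-en-1-ylidene}-6-methylhept-5-en-3-yl (2Z)-2-methylbut-2-enoate
Product: 23 (2E,3S)-2-[(5R)-3,5-dihydroxy-4-methyl-2-oxocyclohex-3-en-1-ylidene]-6-methylhept-5-en-3-yl (2Z)-2-methylbut-2-enoate
Conditions: HF·pyridine, pyridine, THF, 0 °C
Reagents that add atoms: none
Why: Buffered fluoride desilylation should cleave the enol and the secondary silyl ethers without touching the two esters or ionising the allylic alcohol.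

Step 13
Reactants: 23 (2E,3S)-2-[(5R)-3,5-dihydroxy-4-methyl-2-oxocyclohex-3-en-1-ylidene]-6-methylhept-5-en-3-yl (2Z)-2-methylbut-2-enoate
Product: 24 (2E,3S)-2-[(5R)-3-(acetyloxy)-5-hydroxy-4-methyl-2-oxocyclohex-3-en-1-ylidene]-6-methylhept-5-en-3-yl (2Z)-2-methylbut-2-enoate
Conditions: Ac2O (1.05 equiv), Et3N, CH2Cl2, −20 °C
Reagents that add atoms: acetic anhydride (CC(=O)OC(C)=O)
Why: Chemoselective enol acetylation, since the diosphenol OH is deprotonated by Et3N and should be acylated far faster than the neutral secondary allylic alcohol.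

**Compound list**

1 | methyl (2R)-oxirane-2-carboxylate | COC(=O)[C@H]1CO1 | starting material
2 | (2R)-N-methoxy-N-methyloxirane-2-carboxamide | CON(C)C(=O)[C@H]1CO1 | intermediate
3 | 1-[(2R)-oxiran-2-yl]ethan-1-one | CC(=O)[C@H]1CO1 | intermediate
4 | dibenzyl 3-oxopentanedioate | O=C(CC(=O)OCc1ccccc1)CC(=O)OCc1ccccc1 | starting material
5 | dibenzyl 2-[(2R)-2-hydroxy-3-oxobutyl]-3-oxopentanedioate | CC(=O)[C@H](O)CC(C(=O)OCc1ccccc1)C(=O)CC(=O)OCc1ccccc1 | intermediate
6 | benzyl 3-[(5R)-5-acetyl-2-oxooxolan-3-yl]-3-oxopropanoate | CC(=O)[C@H]1CC(C(=O)CC(=O)OCc2ccccc2)C(=O)O1 | intermediate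
7 | benzyl (1S,5R)-4-hydroxy-4-methyl-2,7-dioxo-6-oxabicyclo[3.2.1]octane-3-carboxylate | CC1(O)[C@H]2C[C@H](C(=O)O2)C(=O)C1C(=O)OCc1ccccc1 | intermediate
8 | benzyl (1S,5R)-4-methyl-2,7-dioxo-6-oxabicyclo[3.2.1]oct-3-ene-3-carboxylate | CC1=C(C(=O)OCc3ccccc3)C(=O)[C@@H]2C[C@H]1OC2=O | intermediate
9 | benzyl (1S,5R)-3,4-epoxy-4-methyl-2,7-dioxo-6-oxabicyclo[3.2.1]octane-3-carboxylate | CC12OC1(C(=O)OCc3ccccc3)C(=O)[C@@H]3C[C@H]2OC3=O | intermediate
10 | (1S,5R)-3,4-epoxy-4-methyl-2,7-dioxo-6-oxabicyclo[3.2.1]octane-3-carboxylic acid | CC12OC1(C(=O)O)C(=O)[C@@H]3C[C@H]2OC3=O | intermediate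
11 | (1S,5R)-3-hydroxy-4-methyl-6-oxabicyclo[3.2.1]oct-3-ene-2,7-dione | CC1=C(O)C(=O)[C@@H]2C[C@H]1OC2=O | intermediate
12 | (4R)-2,4-dihydroxy-3-methylcyclohex-2-en-1-one | O=C1CC[C@@H](O)C(C)=C1O | intermediate
13 | (4R)-2,4-bis[(tert-butyldimethylsilyl)oxy]-3-methylcyclohex-2-en-1-one | O=C1CC[C@@H](O[Si](C)(C)C(C)(C)C)C(C)=C1O[Si](C)(C)C(C)(C)C | intermediate
14 | 6-methylhept-5-en-2-one | CC(=O)CCC=C(C)C | starting material
15 | (3S)-6-methyl-3-[(phenylamino)oxy]hept-5-en-2-one | CC(=O)[C@@H](ONc1ccccc1)CC=C(C)C | intermediate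
16 | (3S)-3-hydroxy-6-methylhept-5-en-2-one | CC(=O)[C@@H](O)CC=C(C)C | intermediate
17 | (2Z)-2-methylbut-2-enoic acid (angelic acid) | C/C=C(/C)C(=O)O | starting material
18 | (2Z)-2-methylbut-2-enoic 2,4,6-trichlorobenzoic anhydride | C/C=C(/C)C(=O)OC(=O)c1c(Cl)cc(Cl)cc1Cl | intermediate
19 | (3S)-6-methyl-2-oxohept-5-en-3-yl (2Z)-2-methylbut-2-enoate | C/C=C(/C)C(=O)O[C@@H](CC=C(C)C)C(C)=O | intermediate
20 | (3S)-2-{(5R)-3,5-bis[(tert-butyldimethylsilyl)oxy]-4-methyl-2-oxocyclohex-3-en-1-yl}-2-hydroxy-6-methylhept-5-en-3-yl (2Z)-2-methylbut-2-enoate | C/C=C(/C)C(=O)O[C@@H](CC=C(C)C)C(C)(O)C1C[C@@H](O[Si](C)(C)C(C)(C)C)C(C)=C(O[Si](C)(C)C(C)(C)C)C1=O | intermediate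
21 | methanesulfonate of 20 at the tertiary hydroxyl | C/C=C(/C)C(=O)O[C@@H](CC=C(C)C)C(C)(OS(C)(=O)=O)C1C[C@@H](O[Si](C)(C)C(C)(C)C)C(C)=C(O[Si](C)(C)C(C)(C)C)C1=O | intermediate
22 | (2E,3S)-2-{(5R)-3,5-bis[(tert-butyldimethylsilyl)oxy]-4-methyl-2-oxocyclohex-3-en-1-ylidene}-6-methylhept-5-en-3-yl (2Z)-2-methylbut-2-enoate | C/C=C(/C)C(=O)O[C@@H](CC=C(C)C)/C(C)=C1\C[C@@H](O[Si](C)(C)C(C)(C)C)C(C)=C(O[Si](C)(C)C(C)(C)C)C1=O | intermediate
23 | (2E,3S)-2-[(5R)-3,5-dihydroxy-4-methyl-2-oxocyclohex-3-en-1-ylidene]-6-methylhept-5-en-3-yl (2Z)-2-methylbut-2-enoate | C/C=C(/C)C(=O)O[C@@H](CC=C(C)C)/C(C)=C1\C[C@@H](O)C(C)=C(O)C1=O | intermediate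
24 | (2E,3S)-2-[(5R)-3-(acetyloxy)-5-hydroxy-4-methyl-2-oxocyclohex-3-en-1-ylidene]-6-methylhept-5-en-3-yl (2Z)-2-methylbut-2-enoate | C/C=C(/C)C(=O)O[C@@H](CC=C(C)C)/C(C)=C1\C[C@@H](O)C(C)=C(OC(C)=O)C1=O | target

**Step count and risks**

Total step count: 13. Longest linear sequence: 11 steps (steps 1–7 and 10–13); steps 8 and 9 form the side branch.

Steps most likely to fail:

1. Step 3. What may go wrong: O- instead of C-alkylation of the enolate; aldol addition to the acetyl group before the oxirane is opened, followed by O-cyclisation to a dihydrofuran (interrupted Feist–Benary course); or slow lactonisation that leaves an α-ketol exposed to base and erodes the configuration at C4. Fallback, setting out from 4 and returning at 12: the epoxide is replaced by a Michael acceptor and the stereocentre is set afterwards by an enzyme. Butane-2,3-dione is silylated (Me3SiCl, Et3N) to 3-(trimethylsilyloxy)but-3-en-2-one F1. Base-catalysed Michael addition of 4 to F1 (DBU cat., THF), followed by Knoevenagel-type aldol condensation and desilylation on work-up, should give racemic dibenzyl 5-hydroxy-4-methyl-2-oxocyclohex-3-ene-1,3-dicarboxylate F2. Nucleophilic epoxidation as in step 4 gives the oxirane F3, and hydrogenolysis with double decarboxylation as in step 5 gives racemic 2,4-dihydroxy-3-methylcyclohex-2-en-1-one F4. A lipase (Candida antarctica lipase B, vinyl acetate) is expected by the Kazlauskas rule to acetylate the (4R)-alcohol, giving (1R)-3-hydroxy-2-methyl-4-oxocyclohex-2-en-1-yl acetate F5. F5 is separated from the unreacted (4S)-alcohol and methanolysed (K2CO3, MeOH) to 12. If the enzyme prefers the other enantiomer, the unreacted alcohol is 12.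

2. Step 11. What may go wrong: poor geometric control in the elimination (E/Z mixture), elimination towards the methyl group, or loss of the angelate after acyl shift to the tertiary oxygen. Fallback, setting out from 13 and returning at 22: the alkene is built stereospecifically instead of by elimination. Methyl (2S)-oxirane-2-carboxylate (commercial) is opened at its CH2 terminus by 2-methylprop-1-enylmagnesium bromide with CuI (cat.) to methyl (2S)-2-hydroxy-5-methylhex-4-enoate F6, which is esterified as in step 9 to methyl (2S)-5-methyl-2-{[(2Z)-2-methylbut-2-enoyl]oxy}hex-4-enoate F7. Crossed Claisen acylation of the lithium enolate of 13 (two equivalents) with F7 should give the β-diketone F8. O-triflation of its sodium chelate (NaH, PhNTf2) at the side-chain carbonyl should give the (Z)-enol triflate F9, with the triflate syn to the ring carbonyl. Stille methylation (Me4Sn, Pd(PPh3)4, LiCl, DMF, 50 °C) replaces the triflate by methyl with retention and gives 22.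

3. Step 10. What may go wrong: proton transfer from the acidic α-acyloxy ketone to the enolate, retro-aldol on warming, or 1,2-acyl shift of the angelate in the metal aldolate. Fallback, setting out from 13 and 19 and returning at 20: the basic enolate is replaced by a silyl enol ether. 13 is converted (LiN(iPr)2, Me3SiCl, THF, −78 °C) into (4R)-2,4-bis[(tert-butyldimethylsilyl)oxy]-3-methyl-1-(trimethylsilyloxy)cyclohexa-1,5-diene F10. A Mukaiyama aldol addition of F10 to 19 (BF3·OEt2, CH2Cl2, −78 °C) then gives 20 without a free alkoxide in the flask.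

**Further compounds**

F1 | step 3 | 3-(trimethylsilyloxy)but-3-en-2-one | CC(=O)C(=C)O[Si](C)(C)C
F2 | step 3 | dibenzyl 5-hydroxy-4-methyl-2-oxocyclohex-3-ene-1,3-dicarboxylate (racemic) | CC1=C(C(=O)OCc2ccccc2)C(=O)C(C(=O)OCc2ccccc2)CC1O
F3 | step 3 | dibenzyl 3,4-epoxy-5-hydroxy-4-methyl-2-oxocyclohexane-1,3-dicarboxylate (racemic) | CC12OC1(C(=O)OCc1ccccc1)C(=O)C(C(=O)OCc1ccccc1)CC2O
F4 | step 3 | 2,4-dihydroxy-3-methylcyclohex-2-en-1-one (racemic) | CC1=C(O)C(=O)CCC1O
F5 | step 3 | (1R)-3-hydroxy-2-methyl-4-oxocyclohex-2-en-1-yl acetate | O=C1CC[C@@H](OC(C)=O)C(C)=C1O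
F6 | step 11 | methyl (2S)-2-hydroxy-5-methylhex-4-enoate | COC(=O)[C@@H](O)CC=C(C)C
F7 | step 11 | methyl (2S)-5-methyl-2-{[(2Z)-2-methylbut-2-enoyl]oxy}hex-4-enoate | C/C=C(/C)C(=O)O[C@@H](CC=C(C)C)C(=O)OC
F8 | step 11 | (2S)-1-{(5R)-3,5-bis[(tert-butyldimethylsilyl)oxy]-4-methyl-2-oxocyclohex-3-en-1-yl}-5-methyl-1-oxohex-4-en-2-yl (2Z)-2-methylbut-2-enoate | C/C=C(/C)C(=O)O[C@@H](CC=C(C)C)C(=O)C1C[C@@H](O[Si](C)(C)C(C)(C)C)C(C)=C(O[Si](C)(C)C(C)(C)C)C1=O
F9 | step 11 | (1Z,2S)-1-{(5R)-3,5-bis[(tert-butyldimethylsilyl)oxy]-4-methyl-2-oxocyclohex-3-en-1-ylidene}-5-methyl-1-{[(trifluoromethyl)sulfonyl]oxy}hex-4-en-2-yl (2Z)-2-methylbut-2-enoate | C/C=C(/C)C(=O)O[C@@H](CC=C(C)C)/C(OS(=O)(=O)C(F)(F)F)=C1\C[C@@H](O[Si](C)(C)C(C)(C)C)C(C)=C(O[Si](C)(C)C(C)(C)C)C1=O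
F10 | step 10 | (4R)-2,4-bis[(tert-butyldimethylsilyl)oxy]-3-methyl-1-(trimethylsilyloxy)cyclohexa-1,5-diene | C[Si](C)(C)OC1=CC[C@@H](O[Si](C)(C)C(C)(C)C)C(C)=C1O[Si](C)(C)C(C)(C)C
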